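## Retrosynthetic overview
1. C16 is set last by exo-face hydrogenation of the 16-en-15-one 20, which comes from oxidation of allylic alcohol 19.
2. Ring D (C13–C16) is closed by a 5-exo vinyl-radical cyclisation of the C15 propargylic alcohol 18 onto the C12=C13 alkene.
3. Ring C (C9–C11 and C8–C14, setting C8 and C9) comes from a Diels–Alder reaction of butadiene with the 8-formyl spiro-dihydropyranone 14.
4. Ring B and C10 come from Ti(III) opening of spiro-epoxide 9, Giese addition to an acrylate, and lactonisation.
5. Ring A and the THF acetal come from asymmetric conjugate methylation (C4), an orthoformate Mukaiyama trap (C5–C6), and acetal closure. Ring order: A → THF → B → C → D.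

**Assumptions**
- ent-Kaurane numbering is used throughout. The target is (4R,5R,6S,8S,9S,10R,13R,16R), with 6-OMe on the convex (exo) face of the bicyclic acetal and the 16-Me endo (pointing toward C11/C12).
- In step 3 the ligand enantiomer is the one that gives (R)-5. The sense of induction is taken by analogy with simple 3-alkylcyclohexenones.
- Steps 1, 4, 8 and 11 are telescoped two-operation steps and are each counted once.

## Route

**Step 1**
Reactants: 1, 3-methoxybenzyl alcohol
Product: 2, 3-(hydroxymethyl)cyclohex-2-en-1-one
Conditions: Li, NH3(l), t-BuOH, THF, −78 to −33 °C; then 2 M HCl, THF, rt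
Reagents that add atoms: water, O
Why: Birch reduction, with the alkoxide suppressing benzylic C–O cleavage, gives the 1-methoxy-1,4-diene. Acid then hydrolyses the enol ether and moves the alkene into conjugation.

**Step 2**
Reactants: 2
Product: 3, 3-[(tert-butyldimethylsilyloxy)methyl]cyclohex-2-en-1-one
Conditions: TBSCl, imidazole, CH2Cl2, rt
Reagents that add atoms: TBSCl, CC(C)(C)[Si](C)(C)Cl
Why: Standard silylation. It masks the OH that would otherwise consume and coordinate Me3Al.

**Step 3**
Reactants: 3; 4, trimethylaluminium
Product: 5, (R)-tert-butyldimethyl{[1-methyl-3-(trimethylsilyloxy)cyclohex-2-en-1-yl]methoxy}silane (C4 = R)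
Conditions: 4 (1.5 equiv), CuTC (5 mol %), chiral biphenol phosphoramidite of bis[1-(2-naphthyl)ethyl]amine (10 mol %), Et2O, −30 °C; then TMSOTf, −30 → 0 °C
Reagents that add atoms: trimethylaluminium, C[Al](C)C; TMSOTf, C[Si](C)(C)OS(=O)(=O)C(F)(F)F
Why: Cu-catalysed asymmetric conjugate addition to a β-substituted cyclohexenone creates the C4 quaternary centre under ligand control. O-silylation of the aluminium enolate fixes the enol ether regiospecifically toward C5.

**Step 4**
Reactants: 5; 6, trimethyl orthoformate
Product: 7, (3S,3aS,7aR)-3-methoxy-7a-methylhexahydroisobenzofuran-4(1H)-one (kaurane 4R,5S,6S; cis-fused, OMe exo, C10 ketone)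
Conditions: 6, BF3·OEt2, CH2Cl2, −78 °C; NaHCO3 work-up; crude, CSA (cat.), MeOH, rt
Reagents that add atoms: trimethyl orthoformate, COC(OC)OC (C6 and OMe; the OMe can exchange with MeOH, CO)
Why: Mukaiyama-type alkylation by the dimethoxycarbenium ion forms C5–C6. Acidic MeOH then removes TBS and the C19-OH closes the five-membered mixed acetal. C5 (α to the ketone) and C6 (anomeric) equilibrate to the cis-fused, exo-OMe isomer.

**Step 5**
Reactants: 7; 8, chloroiodomethane
Product: 9, C10/C20 spiro-oxirane of 7 (4R,5R,6S; 10S major)
Conditions: 8, MeLi·LiBr, THF, −78 °C → rt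
Reagents that add atoms: chloroiodomethane, ClCI (C20)
Why: Chloromethyllithium carbenoid 1,2-addition followed by ring closure is faster than enolisation or β-elimination of the β-alkoxy ketone. Attack is from the convex face, but the C10 configuration is erased in step 6, so both epimers converge.

**Step 6**
Reactants: 9; 10, 2,2,2-trifluoroethyl acrylate
Product: 11, spiro-δ-lactone in which C10 carries C20H2–O–C7(=O)–C8H2–C9H2 (4R,5R,6S,10R)
Conditions: 10, Cp2TiCl2, Zn, 2,4,6-collidine·HCl, THF, rt
Reagents that add atoms: 2,2,2-trifluoroethyl acrylate, C=CC(=O)OCC(F)(F)F (C7–C9 and the carbonyl O)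
Why: Ti(III) reductive epoxide opening (Nugent–RajanBabu) gives the tertiary C10 radical. Giese addition occurs on the convex β-face, anti to axial C19 and the THF ring, which sets C10. The C20 alkoxide then lactonises onto the activated ester.

**Step 7**
Reactants: 11; 12, ethyl formate
Product: 13, 8-formyl lactone (exists as the hydroxymethylene tautomer; C8 not defined)
Conditions: 12, NaH, cat. EtOH, THF, 0 °C → rt
Reagents that add atoms: ethyl formate, CCOC=O (C15HO)
Why: Crossed Claisen formylation. C8H2 is the only acidic position, and formation of the stabilised enolate drives the reaction.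

**Step 8**
Reactants: 13
Product: 14, 8-formyl-Δ8(9) spiro-5,6-dihydropyran-2-one (4R,5R,6S,10R), used crude
Conditions: PhSeCl, pyridine, CH2Cl2, 0 °C; then m-CPBA (1 equiv), −78 → 0 °C
Reagents that add atoms: none
Why: α-Selenenylation of the β-dicarbonyl followed by selenoxide syn-elimination toward C9-H. C10 is quaternary, so the alkene cannot deconjugate.

**Step 9**
Reactants: 14; 15, buta-1,3-diene
Product: 16, cis-fused cyclohexene-lactone aldehyde (4R,5R,6S,8S,9S,10R; C12=C13; CHO cis to H9)
Conditions: 15 (excess), ZnCl2 (0.5 equiv), CH2Cl2, −20 °C → rt, sealed tube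
Reagents that add atoms: buta-1,3-diene, C=CC=C (C11–C14)
Why: Diels–Alder reaction of a doubly activated, chelatable dienophile.
- The cyclic Z-alkene enforces the C7/C10-cis (H9/C15-cis) ring fusion.
- The diene adds to the lactone face flanked by C1H2, away from C5/C6, which sets C8 and C9.
- Any hetero-Diels–Alder adduct converges on 16 by Claisen rearrangement.

**Step 10**
Reactants: 16; 17, ethynylmagnesium bromide
Product: 18, C15 propargylic alcohol (C15 epimers, inconsequential)
Conditions: 17, THF, −78 °C; AcOH quench at −78 °C
Reagents that add atoms: ethynylmagnesium bromide, C#C[Mg]Br (C16, C17)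
Why: Grignard 1,2-addition is chemoselective for the aldehyde over the lactone. The cold acidic quench avoids retro-aldol cleavage of the alkoxide.

**Step 11**
Reactants: 18
Product: 19, tetracyclic 16-methylene-15-ol with the bicyclo[3.2.1]octane in place (8S,9S,13R; C15 epimers)
Conditions: n-Bu3SnH, AIBN, PhH (0.02 M), 80 °C; then PPTS, MeOH/CH2Cl2, rt
Reagents that add atoms: none
Why: Stannyl-radical-initiated enyne cyclisation.
- Bu3Sn• adds to C17, and the resulting C16 vinyl radical closes 5-exo-trig onto C13. This can only occur from the face bearing C15, which sets C13.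
- The C12 radical then abstracts H.
- Mild protodestannylation reveals the exocyclic methylene. Any acetal exchange in MeOH is degenerate.

**Step 12**
Reactants: 19
Product: 20, 16-en-15-one (16,17-didehydro target)
Conditions: DMP, NaHCO3, CH2Cl2, rt
Reagents that add atoms: none
Why: Dess–Martin oxidation converges both C15 epimers on the enone under buffered, acetal-safe conditions.

**Step 13**
Reactants: 20
Product: 21, ludongnin I
Conditions: H2 (1 atm), 10% Pd/C, EtOAc, rt
Reagents that add atoms: none
Why: Heterogeneous hydrogenation of the α-methylene ketone from the open exo face (the C14 side) places H16 exo and the methyl endo (16R). The alkene cannot isomerise into the ring (Bredt). Neutral conditions in the final step prevent epimerisation of this kinetic centre.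

## Compound list

| No. | Name | SMILES | Role |
|---|---|---|---|
| 1 | 3-methoxybenzyl alcohol | COc1cccc(CO)c1 | starting material |
| 2 | 3-(hydroxymethyl)cyclohex-2-enone | O=C1C=C(CO)CCC1 | intermediate |
| 3 | TBS ether of 2 | O=C1C=C(CO[Si](C)(C)C(C)(C)C)CCC1 | intermediate |
| 4 | trimethylaluminium | C[Al](C)C | starting material |
| 5 | (R)-TMS enol ether | C[Si](C)(C)OC1=C[C@](C)(CO[Si](C)(C)C(C)(C)C)CCC1 | intermediate |
| 6 | trimethyl orthoformate | COC(OC)OC | starting material |
| 7 | bicyclic keto acetal | CO[C@H]1OC[C@]2(C)CCCC(=O)[C@H]12 | intermediate |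
| 8 | chloroiodomethane | ClCI | starting material |
| 9 | spiro-epoxide (major epimer) | CO[C@H]1OC[C@]2(C)CCC[C@@]3(CO3)[C@H]12 | intermediate |
| 10 | 2,2,2-trifluoroethyl acrylate | C=CC(=O)OCC(F)(F)F | starting material |
| 11 | spiro-δ-lactone | CO[C@H]1OC[C@]2(C)CCC[C@]3(COC(=O)CC3)[C@H]12 | intermediate |
| 12 | ethyl formate | CCOC=O | starting material |
| 13 | 8-formyl lactone | CO[C@H]1OC[C@]2(C)CCC[C@]3(COC(=O)C(C=O)C3)[C@H]12 | intermediate |
| 14 | 8-formyl-Δ8(9) lactone | CO[C@H]1OC[C@]2(C)CCC[C@]3(COC(=O)C(C=O)=C3)[C@H]12 | intermediate |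
| 15 | buta-1,3-diene | C=CC=C | starting material |
| 16 | Diels–Alder adduct | CO[C@H]1OC[C@]2(C)CCC[C@]3(COC(=O)[C@@]4(C=O)CC=CC[C@H]43)[C@H]12 | intermediate |
| 17 | ethynylmagnesium bromide | C#C[Mg]Br | starting material |
| 18 | propargylic alcohol | CO[C@H]1OC[C@]2(C)CCC[C@]3(COC(=O)[C@@]4(C(O)C#C)CC=CC[C@H]43)[C@H]12 | intermediate |
| 19 | 16-methylene-15-ol | CO[C@H]1OC[C@]2(C)CCC[C@]3(COC(=O)[C@@]45C[C@@H](CC[C@H]43)C(=C)C5O)[C@H]12 | intermediate |
| 20 | 16-en-15-one | CO[C@H]1OC[C@]2(C)CCC[C@]3(COC(=O)[C@@]45C[C@@H](CC[C@H]43)C(=C)C5=O)[C@H]12 | intermediate |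
| 21 | ludongnin I | CO[C@H]1OC[C@]2(C)CCC[C@]3(COC(=O)[C@@]45C[C@@H](CC[C@H]43)[C@@H](C)C5=O)[C@H]12 | target |

## Step count
Total steps: 13. Longest linear sequence: 13 (fully linear).

## Steps most likely to fail
1. **Step 9, together with step 8.** Dienophile 14 is labile and C9 is neopentyl.
   - Fallback: use 2-(TBSO)buta-1,3-diene, which is much more reactive and "para"-selective, giving a C12 silyl enol ether with nucleophilic C13.
   - After ethynylation, close ring D by Au(I)-catalysed 5-exo-dig cyclisation of the silyl enol ether onto the alkyne.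
   - Then remove the C12 ketone via the tosylhydrazone and catecholborane.
2. **Step 11.** Risks are competing hydrostannation, 1,5-H transfer, and rearrangement to the bicyclo[2.2.2] skeleton.
   - Fallback: abandon the radical closure. Convert the alkyne to the 2-iodoalkene (B-iodo-9-BBN, then AcOH).
   - Form C16–C13 by an intramolecular reductive Heck reaction (Pd(0), HCO2Na).
3. **Step 3.** The ee and the enolate trapping are untested with a CH2OTBS β-substituent.
   - Fallback: run a racemic Me2CuLi/TMSCl addition and close the acetal in step 4 with (−)-menthol instead of MeOH.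
   - Separate the diastereomeric menthyl acetals and carry the correct one forward.
   - Exchange the menthyl group for OMe (CSA, MeOH) before step 13.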